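## Retrosynthetic overview

1. The enal is unveiled last by allylic oxidation of a 2-isopropenyl group (C(=CH2)CH3 → C(=CH2)CHO); the side chain is an (R)-1-arylethyl tiglate made by catalytic asymmetric ketone reduction and acylation.
2. Key disconnection: the dihydrofuran ring (O1–C2–C3–C3a–C7a) comes from ring contraction of a trans-4-acetoxy-2,2-dimethylchroman-3-ol. A 1,2-shift of the ring oxygen from CMe2 to the activated carbinol carbon forms O1–C2 with inversion and releases the isopropenyl group.
3. Enabling feature: C2 carries both the ring oxygen O1 and an exocyclic, fully substituted sp2 carbon (the C(=CH2)CHO carbon, a former CMe2). O1–C2–C(=CH2) is therefore the 1,2-oxygen-shifted isomer of the O1–CMe2–CH(O) unit of a chroman, and the trans C2–O1/C3–OAc pair is the trans hydroxy acetate from SN2 opening of a chromene 3,4-epoxide.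
4. The two ring stereocentres trace back to a Jacobsen epoxidation of a 2,2-dimethyl-2H-chromene and acetate opening at the benzylic carbon.
5. Ring order: benzene ring (purchased, 4-hydroxyacetophenone) → pyran ring (chromene annulation, temporary; its transient oxirane is opened at once) → dihydrofuran ring, closed last at the expense of the pyran ring.

Key step: step 6

Assumption: the (S,S)-Mn(salen) catalyst is taken to give the (3S,4S)-epoxide and the (R,R)-TsDPEN–Ru catalyst the (R)-carbinol, the usual sense for 2,2-dimethylchromenes and aryl methyl ketones; if either sense proved opposite, the enantiomeric catalyst would be used.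

## Route

Step 1
Reactants: 1 4-hydroxyacetophenone; 2 3-methylbut-2-enal diethyl acetal (1,1-diethoxy-3-methylbut-2-ene)
Product: 3 1-(2,2-dimethyl-2H-chromen-6-yl)ethanone
Conditions: 3-picoline (0.25 equiv), p-xylene, 140 °C, EtOH distilled off
Reagents that add atoms: none
Why: Base-mediated chromenylation of a phenol with an enal acetal (transacetalisation, loss of EtOH to the ortho-quinone-methide-type dienone, then oxa-6π electrocyclisation) builds the pyran ring, and the para-substituted phenol has two equivalent ortho positions, so only the 6-acetyl chromene can form.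

Step 2
Reactants: 3 1-(2,2-dimethyl-2H-chromen-6-yl)ethanone
Product: 4 (R)-1-(2,2-dimethyl-2H-chromen-6-yl)ethanol
Conditions: RuCl[(R,R)-TsDPEN](p-cymene) (1 mol%), HCO2H/Et3N (5:2), 30 °C
Reagents that add atoms: none
Why: Noyori asymmetric transfer hydrogenation of an aryl methyl ketone, in which the (R,R)-TsDPEN–Ru hydride should deliver hydrogen to the face that gives the (R)-1-arylethanol (outer-sphere six-membered transition state with CH/π contact to the aryl group), while the unpolarised chromene C=C is not reduced.

Step 3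
Reactants: 4 (R)-1-(2,2-dimethyl-2H-chromen-6-yl)ethanol; 5 tigloyl chloride ((E)-2-methylbut-2-enoyl chloride)
Product: 6 (R)-1-(2,2-dimethyl-2H-chromen-6-yl)ethyl (E)-2-methylbut-2-enoate
Conditions: pyridine (3 equiv), DMAP (0.1 equiv), CH2Cl2, 0 °C to rt
Reagents that add atoms: none
Why: DMAP-catalysed acylation of the secondary benzylic alcohol with the acid chloride breaks no bond at the stereocentre, and pyridine in place of a trialkylamine avoids vinylketene formation and deconjugation of the (E)-2-methylbut-2-enoyl unit.

Step 4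
Reactants: 6 (R)-1-(2,2-dimethyl-2H-chromen-6-yl)ethyl (E)-2-methylbut-2-enoate
Product: 7 (R)-1-[(3S,4S)-3,4-epoxy-2,2-dimethylchroman-6-yl]ethyl (E)-2-methylbut-2-enoate
Conditions: (S,S)-Jacobsen Mn(III)(salen)Cl (4 mol%), 4-phenylpyridine N-oxide (0.2 equiv), aq. NaOCl (pH 11.3), CH2Cl2, 0 °C
Reagents that add atoms: sodium hypochlorite, [Na+].[O-]Cl
Why: Jacobsen–Katsuki epoxidation, for which 2,2-dimethylchromenes (cis-disubstituted, aryl-conjugated alkenes) are privileged substrates, should place the oxygen on the face giving the (3S,4S)-epoxide under catalyst control, while the electron-poor trisubstituted tiglate alkene does not react.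

Step 5
Reactants: 7 (R)-1-[(3S,4S)-3,4-epoxy-2,2-dimethylchroman-6-yl]ethyl (E)-2-methylbut-2-enoate
Product: 8 (R)-1-[(3S,4R)-4-acetoxy-3-hydroxy-2,2-dimethylchroman-6-yl]ethyl (E)-2-methylbut-2-enoate
Conditions: AcOH (5 equiv), Bu4NOAc (1.5 equiv), MeCN, 40 °C
Reagents that add atoms: acetic acid, CC(=O)O
Why: Regio- and stereospecific SN2 opening of the epoxide by acetate at the benzylic C4 (C3 is neopentylic) with inversion should give the trans (3S,4R) hydroxy acetate, the buffered acetate medium keeping the opening on the SN2 side and leaving the benzylic tiglate alone.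

Step 6
Reactants: 8 (R)-1-[(3S,4R)-4-acetoxy-3-hydroxy-2,2-dimethylchroman-6-yl]ethyl (E)-2-methylbut-2-enoate
Product: 11 (R)-1-[(2S,3R)-3-acetoxy-2-(prop-1-en-2-yl)-2,3-dihydro-1-benzofuran-5-yl]ethyl (E)-2-methylbut-2-enoate, via triflate 9 (not isolated), via tertiary carbocation 10 (not isolated)
Conditions: Tf2O (1.2 equiv), 2,6-di-tert-butyl-4-methylpyridine (3 equiv), CH2Cl2, −78 °C to rt
Reagents that add atoms: none
Why: O-triflation gives 9, in which the equatorial C3–OTf bond of the trans-diequatorial half-chair lies antiperiplanar to the ring bond C2–O1, so O1 displaces triflate from the rear (3-exo-tet, O1-bridged oxiranium), the old O1–CMe2 bond breaks to the tertiary cation 10 and loss of a methyl proton to the hindered base leaves the isopropenyl group (overall a 1,2-oxygen shift with E1 termination). The closest known reaction type is the ring-oxygen 1,2-shift of activated 2,2-dimethylchroman-3-ols, which contract to 2-(2-substituted prop-2-yl)-2,3-dihydrobenzofurans, and of equatorial pyranoside triflates, which contract to furanosides. The dihydrofuran ring (O1, C2, C3, C3a, C7a of 11) is closed by this intramolecular SN2 attack of O1 on the carbinol carbon and becomes the only heterocycle once the pyran C–O bond has broken, a six-to-five ring contraction. The C2 stereocentre of 11 (chroman C3) is set by stereospecific inversion, O1 entering anti to the triflate, while the acetoxy-bearing carbon is not touched, so the trans (3S,4R) hydroxy acetate can only give the trans (2S,3R) product. The step needs migration of O1 to win over migration of the aryl carbon C4a (equally antiperiplanar), over rear-side participation of the C4 acetate and over a 1,2-methyl shift (both possible only from the diaxial conformer), and it needs proton loss from CH3 instead of C2–H. The substrate secures this through the gem-dimethyl group (O1 migration releases a tertiary cation), the electron-poor acetoxy group at C4 (aryl migration would leave a poor α-acyloxy cation), the syn-axial OAc/CH3 clash that disfavours the diaxial conformer, and the six methyl hydrogens of 10 against one C2–H that is deactivated by two adjacent C–O bonds.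

Step 7
Reactants: 11 (R)-1-[(2S,3R)-3-acetoxy-2-(prop-1-en-2-yl)-2,3-dihydro-1-benzofuran-5-yl]ethyl (E)-2-methylbut-2-enoate
Product: 13 (R)-1-[(2S,3R)-3-acetoxy-2-(3-oxoprop-1-en-2-yl)-2,3-dihydro-1-benzofuran-5-yl]ethyl (E)-2-methylbut-2-enoate, via allylic alcohol 12 (not isolated)
Conditions: SeO2 (1.5 equiv), 1,4-dioxane, 70 °C
Reagents that add atoms: selenium dioxide, O=[Se]=O
Why: Riley allylic oxidation (ene reaction of SeO2 at the electron-rich 1,1-disubstituted alkene, [2,3]-shift to the primary allylic alcohol 12, further oxidation to the 2-substituted acrolein) should follow the usual CH3-over-CH preference at a geminally disubstituted alkene, the conjugated tiglate alkene being far less reactive and no stereocentre being touched.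

## Compound list

1 | 4-hydroxyacetophenone | CC(=O)c1ccc(O)cc1 | starting material
2 | 3-methylbut-2-enal diethyl acetal (1,1-diethoxy-3-methylbut-2-ene) | CCOC(OCC)C=C(C)C | starting material
3 | 1-(2,2-dimethyl-2H-chromen-6-yl)ethanone | CC1(C)C=Cc2cc(C(C)=O)ccc2O1 | intermediate
4 | (R)-1-(2,2-dimethyl-2H-chromen-6-yl)ethanol | CC1(C)C=Cc2cc([C@@H](C)O)ccc2O1 | intermediate
5 | tigloyl chloride ((E)-2-methylbut-2-enoyl chloride) | C/C=C(\C)C(=O)Cl | starting material
6 | (R)-1-(2,2-dimethyl-2H-chromen-6-yl)ethyl (E)-2-methylbut-2-enoate | CC1(C)C=Cc2cc([C@@H](C)OC(=O)/C(C)=C/C)ccc2O1 | intermediate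
7 | (R)-1-[(3S,4S)-3,4-epoxy-2,2-dimethylchroman-6-yl]ethyl (E)-2-methylbut-2-enoate | CC1(C)Oc2ccc([C@@H](C)OC(=O)/C(C)=C/C)cc2[C@@H]3O[C@H]13 | intermediate
8 | (R)-1-[(3S,4R)-4-acetoxy-3-hydroxy-2,2-dimethylchroman-6-yl]ethyl (E)-2-methylbut-2-enoate (trans) | CC1(C)Oc2ccc([C@@H](C)OC(=O)/C(C)=C/C)cc2[C@@H](OC(C)=O)[C@@H]1O | intermediate
9 | C3 triflate of 8 | CC1(C)Oc2ccc([C@@H](C)OC(=O)/C(C)=C/C)cc2[C@@H](OC(C)=O)[C@@H]1OS(=O)(=O)C(F)(F)F | intermediate
10 | tertiary 2-propyl carbocation (triflate salt; open form of the O1-bridged oxiranium ion) | C[C+](C)[C@@H]1Oc2ccc([C@@H](C)OC(=O)/C(C)=C/C)cc2[C@H]1OC(C)=O.[O-]S(=O)(=O)C(F)(F)F | intermediate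
11 | (R)-1-[(2S,3R)-3-acetoxy-2-(prop-1-en-2-yl)-2,3-dihydro-1-benzofuran-5-yl]ethyl (E)-2-methylbut-2-enoate (trans) | C=C(C)[C@@H]1Oc2ccc([C@@H](C)OC(=O)/C(C)=C/C)cc2[C@H]1OC(C)=O | intermediate
12 | (R)-1-[(2S,3R)-3-acetoxy-2-(3-hydroxyprop-1-en-2-yl)-2,3-dihydro-1-benzofuran-5-yl]ethyl (E)-2-methylbut-2-enoate | C=C(CO)[C@@H]1Oc2ccc([C@@H](C)OC(=O)/C(C)=C/C)cc2[C@H]1OC(C)=O | intermediate
13 | (R)-1-[(2S,3R)-3-acetoxy-2-(3-oxoprop-1-en-2-yl)-2,3-dihydro-1-benzofuran-5-yl]ethyl (E)-2-methylbut-2-enoate | C=C(C=O)[C@@H]1Oc2ccc([C@@H](C)OC(=O)/C(C)=C/C)cc2[C@H]1OC(C)=O | target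

## Step count and risks

Total step count: 7. Longest linear sequence: 7 steps (1 → 13).

Steps most likely to fail:

Step 6 (key step). The triflate may be captured from the rear by the carbonyl oxygen of the neighbouring acetate (acetoxonium formation from the diaxial conformer). A 1,2-methyl or aryl shift may compete, or the tertiary cation may be intercepted before it loses a proton. The fallback sets out from 8 and comes back at 11. It exchanges the acetate for an ester that keeps C4 electron-poor but whose carbonyl oxygen is too weakly nucleophilic to participate. Methanolysis of 8 (K2CO3, MeOH, 0 °C; the conjugated, α-branched tiglate should survive) should give the trans-diol F1. The less hindered benzylic hydroxyl is then acylated (Cl3CCOCl, pyridine, CH2Cl2, −78 °C) to the 4-O-trichloroacetate F2. The same activation (Tf2O, 2,6-di-tert-butyl-4-methylpyridine, CH2Cl2, −78 °C to rt), through the C3 triflate F3, should give the ring-contracted trichloroacetate F4. The activated ester is removed selectively (NaHCO3, MeOH, 0 °C) to give the trans alcohol F5, and acetylation (Ac2O, pyridine, DMAP, 0 °C) returns 11.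

Step 7. The oxidation may stall at the allylic alcohol or attack the C2–H, and the warm, mildly acidic selenium medium may trigger loss of acetic acid across C2–C3 with aromatisation to the benzofuran. The fallback sets out from 11 and comes back at 13, using a selenium-free two-stage oxidation at or below room temperature. Ene-type allylic chlorination with hypochlorous acid made in situ (Ca(OCl)2, solid CO2, CH2Cl2/H2O, 0 °C) should give the allylic chloride F6 with the same methyl-over-methine preference. N-oxide oxidation of this chloride (N-methylmorpholine N-oxide, NaI cat., MeCN, rt) should then give 13 under neutral conditions.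

Step 5. The benzylic C4–O bond may ionise before acetate attacks (the ring oxygen is ortho and the C6 substituent is an alkyl donor). That would erode the trans selectivity and could start solvolysis of the side-chain benzylic ester. The fallback sets out from 3 and comes back at 8. Epoxidation and opening are run while C6 still carries the acetyl group, whose acceptor effect para to O1 disfavours ionisation at C4. Jacobsen epoxidation of 3 with the (S,S)-catalyst should give the epoxy ketone F7. Opening with AcOH/Bu4NOAc should give the trans hydroxy acetate F8, and transfer hydrogenation with the (R,R)-TsDPEN–Ru catalyst the diol F9. The unhindered side-chain carbinol is then acylated selectively with 5 (1.05 equiv, pyridine, DMAP cat., CH2Cl2, −20 °C), the ring C3–OH being neopentylic, to return to 8.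

## Further compounds

F1 | step 6 | (R)-1-[(3S,4R)-3,4-dihydroxy-2,2-dimethylchroman-6-yl]ethyl (E)-2-methylbut-2-enoate | CC1(C)Oc2ccc([C@@H](C)OC(=O)/C(C)=C/C)cc2[C@@H](O)[C@@H]1O
F2 | step 6 | (R)-1-[(3S,4R)-3-hydroxy-2,2-dimethyl-4-(trichloroacetoxy)chroman-6-yl]ethyl (E)-2-methylbut-2-enoate | CC1(C)Oc2ccc([C@@H](C)OC(=O)/C(C)=C/C)cc2[C@@H](OC(=O)C(Cl)(Cl)Cl)[C@@H]1O
F3 | step 6 | C3 triflate of F2 | CC1(C)Oc2ccc([C@@H](C)OC(=O)/C(C)=C/C)cc2[C@@H](OC(=O)C(Cl)(Cl)Cl)[C@@H]1OS(=O)(=O)C(F)(F)F
F4 | step 6 | (R)-1-[(2S,3R)-2-(prop-1-en-2-yl)-3-(trichloroacetoxy)-2,3-dihydro-1-benzofuran-5-yl]ethyl (E)-2-methylbut-2-enoate | C=C(C)[C@@H]1Oc2ccc([C@@H](C)OC(=O)/C(C)=C/C)cc2[C@H]1OC(=O)C(Cl)(Cl)Cl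
F5 | step 6 | (R)-1-[(2S,3R)-3-hydroxy-2-(prop-1-en-2-yl)-2,3-dihydro-1-benzofuran-5-yl]ethyl (E)-2-methylbut-2-enoate | C=C(C)[C@@H]1Oc2ccc([C@@H](C)OC(=O)/C(C)=C/C)cc2[C@H]1O
F6 | step 7 | (R)-1-[(2S,3R)-3-acetoxy-2-(3-chloroprop-1-en-2-yl)-2,3-dihydro-1-benzofuran-5-yl]ethyl (E)-2-methylbut-2-enoate | C=C(CCl)[C@@H]1Oc2ccc([C@@H](C)OC(=O)/C(C)=C/C)cc2[C@H]1OC(C)=O
F7 | step 5 | 1-[(3S,4S)-3,4-epoxy-2,2-dimethylchroman-6-yl]ethanone | CC1(C)Oc2ccc(C(C)=O)cc2[C@@H]3O[C@H]13
F8 | step 5 | 1-[(3S,4R)-4-acetoxy-3-hydroxy-2,2-dimethylchroman-6-yl]ethanone | CC1(C)Oc2ccc(C(C)=O)cc2[C@@H](OC(C)=O)[C@@H]1O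
F9 | step 5 | (3S,4R)-3-hydroxy-6-[(R)-1-hydroxyethyl]-2,2-dimethylchroman-4-yl acetate | CC1(C)Oc2ccc([C@@H](C)O)cc2[C@@H](OC(C)=O)[C@@H]1O
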